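The runs come from a simulation from invented constants; scatter was added.

The ratio of incoming ligand to starting complex charged in this flask is 1.00, and a complex with two exchanged holds two ligands, so at most 50.0 % of the starting complex charged can stand as that product. Counted by the charges, the incoming ligand is the limiting reagent for that product.

| flask | starting complex | incoming ligand | leaving ligand | remark | time |
|---|---|---|---|---|---|
| violet | 1 M | 1 M | 0.67 M | run made earlier |  |
| amber | 1 M | 1 M | 1.5 M | run made earlier |  |
| flask | 1.0 M | 1.00 M | 1.00 M |  | 6.0 h |

| run | time / h | complex with two exchanged / % | starting complex / % |
|---|---|---|---|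
| violet | 0.0667 | 6.3 | 12.2 |
| violet | 0.250 | 13.0 | 2.6 |
| violet | 1.33 | 3.1 | 0 |
| violet | 6.00 | 0.9 | 0.2 |
| amber | 0.0667 | 5.4 | 13.5 |
| amber | 0.250 | 12.6 | 2.0 |
| amber | 1.33 | 3.4 | 0.1 |
| amber | 6.00 | 1.0 | 0 |

(readings scatter by 0.5 percentage points)

- time up to 6.0 h at which complex with two exchanged stands highest
- the amount of complex with two exchanged, in percent of the starting complex charged, at that time
- the first time at which complex with two exchanged reaches 8.9 %, in the same percent



I keep the books on the incoming ligand, as fractions of its charge. The violet and amber runs have the same ratio, and their highest readings of complex with two exchanged both stand at 0.250 h: 13.0 % and 12.6 %. That gap of 0.4 percentage points compares with a scatter of 0.5 points, though the leaving ligand goes from 0.67 M to 1.5 M. The first entry is therefore the ligand held in that product at its highest reading, which is the mean reading over the ceiling: 25.6 %, the kept share. The fraction left, 74.4 %, is the second entry: ligand still free or in forms nobody read, so the readings can't close the books. This flask's leaving ligand lies between the two runs, so I commit to the kept share times the ceiling, 12.8 %, near 0.250 h.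

The forecast gives 14.5 % at 0.17 h and reaches the asked level at 0.1 h. Its time is earlier than mine, and of that maximum it says that it “seems likely, though it is unmeasured”.

The flask gives 12.7 % at 0.250 h and first reaches the level at 0.0986 h, so the forecast's time is low by a factor of 1.47, while its amount and first time stand within their margins.

    starting complex + incoming ligand → leaving ligand + complex with one exchanged (k = 0.00434 /M/s)
    complex with one exchanged + incoming ligand → leaving ligand + complex with two exchanged (k = 0.00248 /M/s)
    complex with two exchanged + incoming ligand → leaving ligand + complex with three exchanged (k = 0.00105 /M/s)
    complex with three exchanged + incoming ligand → leaving ligand + complex with four exchanged (k = 0.00802 /M/s)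
    2 starting complex → self-condensation product (k = 0.00744 /M/s)
    complex with two exchanged ⇌ isomer of the product (K = 25.0, k = 6.70 × 10⁻⁴ /s)

The kept share of this flask is 25.4 %, beside 25.6 % read from the runs. In the neighbour charged with 0.40 M of incoming ligand, the ceiling is 20.0 %, and the carried share gives 5.12 %. That neighbour gives 4.26 %, a kept share of 21.3 %. At 6.00 h, self-condensation product, each counted as the two starting complexes it holds, stands at 61.2 % of the starting complex charged in this flask and at 79.0 % in that neighbour.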